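The forms of the catalyst (free catalyst, idle complex, spent catalyst counted per catalyst that went into it) always add up to the charge, so what you watch is how that charge is shared.

    2 free catalyst → spent catalyst (k1 = 0.036 M⁻¹ s⁻¹)
    free catalyst + added ligand ⇌ idle complex (K2 = 530 M⁻¹, k2 = 0.016 M⁻¹ s⁻¹)
    substrate + coupling partner + free catalyst → free catalyst + target (k3 = 0.014 M⁻² s⁻¹)

substrate 0.80 M; coupling partner 0.840 M; free catalyst 0.80 mM; added ligand 1.7 mM

- apparent order in free catalyst when 20 % of the substrate are converted (percent change of the rate of making target for one percent more free catalyst charged)

At a given conversion [substrate] and [coupling partner] are set by the charges of those two. The order in free catalyst is then the response of [free catalyst] at that mark. Taking both at their mean, at 10.0 % conversion, gives 20.9 M·s for the exposure, the time integral of [free catalyst] needed to reach 20 % conversion. The exact integral gives 21.1 M·s, so the mean errs by 1.17 %.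

Turn the catalyst charge first, with loss to spent catalyst as its one fate. [free catalyst] then falls exponentially in exposure. By this reckoning its share at the mark is 22.2 % at any charge, the order is exactly one, and with this charge the mark comes at 16.9 h.

Now turn on the added ligand. The forward half-life of free catalyst into idle complex, 7.08 h, is shorter than that run. At full equilibrium from the start, with added ligand as charged and 0.901 idle complex per free catalyst, my share at the mark becomes 23.8 %. More catalyst shortens the run, so I expect the flask to move toward the lower share. If one doubling went the whole way, the order would be 0.899, and that is my number.

The forecast says 0.97, within 0.8 to 1.15, higher than mine, holding that “the second-order catalyst death acts like a first-order loss”. Its number sits near plain proportion.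

The simulation gives 0.83, lower than my number and lower than the forecast's. Watch the forward half-life of free catalyst into idle complex, 7.9 h at 10.8 h, which is shorter than the 10.8 h by which half of the target made up to 50.0 h is made. At the mark, at 22.7 h, free catalyst holds 18.4 % of the catalyst and idle complex 18.3 %, and the free share is lower than both of mine. The exposure then means a mean [free catalyst] of 31.9 % of the charge. In the flask with twice the catalyst, the time to the mark is 0.480 of this one, and the same exposure means a mean of 33.2 % of its charge.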